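All runs are simulated with made-up constants; scatter was added.

Slowness is what I have to reckon with here: in the west run the starting material reads 0 % by 2.50 d, but the isomer of the product reads 7 % at 5.00 d and 12 % at 12.0 d. So I treat the capture of material by the first nucleophile as the large, early event and compute only a small, late correction to it. That correction is the isomer share, the isomer as a fraction of target plus isomer, both counted as fractions of the starting material charged.

| flask | starting material | first nucleophile | gas | remark | time |
|---|---|---|---|---|---|
| west | 0.90 M | 0.73 M | 120 mM (held) | run made earlier |  |
| north-west | 0.90 M | 2.4 M | 120 mM (held) | run made earlier |  |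
| Tuesday's | 0.90 M | 0.540 M | 120 mM (held) |  | 25 d |
| Wednesday's | 0.90 M | 1.10 M | 120 mM (held) |  | 25 d |
| Sunday's | 0.90 M | 2.20 M | 120 mM (held) |  | 25 d |

| run | time / d | isomer of the product / % | other capture product / % | target / % | solvolysis product / % | starting material / % |
|---|---|---|---|---|---|---|
| west | 1.04 | 4 | 10 | 42 | 40 | 3 |
| west | 2.50 | 7 | 10 | 42 | 41 | 0 |
| west | 5.00 | 7 | 8 | 39 | 40 | 0 |
| west | 12.0 | 12 | 10 | 39 | 41 | 0 |
| north-west | 1.04 | 3 | 5 | 73 | 15 | 3 |
| north-west | 2.50 | 7 | 2 | 72 | 17 | 3 |
| north-west | 5.00 | 7 | 4 | 65 | 18 | 0 |
| north-west | 12.0 | 17 | 4 | 61 | 16 | 0 |

(each reading ± 2 percentage points)

- the earlier runs were read with a standard deviation of 2 percentage points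
- at the start none of the gas is in solution

- which of these there is most of at the end, counted by the starting material in it, Tuesday's (other capture product / isomer of the product / target / solvolysis product)
- which of these there is most of at the end, counted by the starting material in it, Wednesday's (other capture product / isomer of the product / target / solvolysis product)
- which of these there is most of at the end, counted by the starting material in it, Sunday's (other capture product / isomer of the product / target / solvolysis product)
- final amount of the leader among these, as a percentage of the starting material charged, in Tuesday's
- final amount of the leader among these, as a percentage of the starting material charged, in Wednesday's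
- final amount of the leader among these, as a percentage of the starting material charged, in Sunday's

At the last reading the share is 23.5 % in the west run, charged with 0.73 M of first nucleophile, and 21.8 % in the north-west run, charged with 2.4 M, and the mean of these readings is 22.7 %. The bench rule says a slow leak grows in step with time, which gives 47.2 % at 25 d, and I take that as the upper end of my estimate. The border of the rule shows in a ratio: from 5.00 d to 12.0 d time grew 2.40-fold, but the mean share, from 12.5 %, grew less than that, 1.82-fold. With a scatter of 2 percentage points this bend is a hint, yet the asked time is 2.08 times the time of the last reading. So I commit to the midpoint between the last reading and that upper end, an end isomer share of 34.9 %. Sunday's charge is 0.917 of the north-west one, so I take the north-west target plus isomer, 78.0 %, as its capture, which leaves about 50.8 % as target in Sunday's flask.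

The forecast gives solvolysis product at 49 % for Tuesday's, target at 34 % for Wednesday's and target at 45 % for Sunday's, on these grounds: “That leaves about 57% of it after 25 d, assuming simple first-order loss.” It keeps 57 per cent of the target where I keep 65.1 %, so for Sunday's I stand higher than it does.

The flask gives solvolysis product at 45.3 % in Tuesday's, target at 42.5 % in Wednesday's and target at 55.4 % in Sunday's.

    starting material → intermediate (k = 0.190 h⁻¹)
    target ⇌ isomer of the product (K = 0.380, k = 0.00140 h⁻¹)
    intermediate → side product (k = 0.130 h⁻¹)
    intermediate → solvolysis product (k = 0.720 h⁻¹)
    first nucleophile + intermediate → target (k = 1.70 M⁻¹ h⁻¹)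
    second nucleophile + intermediate → other capture product (k = 5.20 M⁻¹ h⁻¹)
    gas ⇌ second nucleophile, rate k7*(csat - [second nucleophile]) (kL = 0.100 h⁻¹)

In Wednesday's flask half of the solvolysis turnover up to 25 d is done by 0.184 d, whereas the half-life of target by the forward step to the isomer alone, at 0.152 d, is 21 d, 112 times longer. In Wednesday's flask the capture split is laid down early, under kinetic control, and the isomer share grows afterwards. At 25 d that share stands at 26.2 % in Wednesday's flask, below my 34.9 %, and target there is 41.7 % at 250 d. In the neighbour of Wednesday's charged with 0.44 M of first nucleophile, my share applied to its target plus isomer gives 20.7 % as target, and that flask holds 23.5 % at 25.0 d.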